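**Retrosynthetic overview**

1. Feature: with the lactone numbered O1, C2(=O), C3, C4, C5, the carbon C4 carries both C5 and the CH2–(3-hydroxy-4-methoxyphenyl) arm, so this aryl–CH2 bond is traced back to the CH2 of a cyclopropane fused across C3–C4 of a lactone ester.
2. Target ⇐ trans bis-benzyl ether lactone (double hydrogenolysis) ⇐ C3-quaternary lactone methyl ester (Krapcho loss of CO2Me, equilibration to trans).
3. Key disconnection, one pot: the aryl–CH2 bond of the C4 arm and the C3–CH2Ar bond ⇒ methyl (1S,5R)-2-oxo-3-oxabicyclo[3.1.0]hexane-1-carboxylate + 3-benzyloxy-4-methoxyphenylmagnesium bromide (copper catalysis) + 4-benzyloxy-3-methoxybenzyl bromide.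
4. Bicyclic lactone ⇐ (R)-epichlorohydrin + dimethyl malonate; Grignard reagent ⇐ 5-bromo-2-methoxyphenol; benzyl bromide ⇐ O-benzylvanillin.
5. Ring order: cyclopropane and γ-lactone are formed together in step 1, the cyclopropane is opened in the key step, and the lactone is the only non-aromatic ring carried to the target.

Key step: step 6

Remark: the target is read from its SMILES as the (3R,4R) lactone with the two arylmethyl arms trans; 4-benzyloxy-3-methoxybenzaldehyde is taken as a catalogue chemical (it is otherwise one benzylation from vanillin).

**Route**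

Step 1
Reactants: 1 (R)-epichlorohydrin; 2 dimethyl malonate
Product: 6 methyl (1S,5R)-2-oxo-3-oxabicyclo[3.1.0]hexane-1-carboxylate, via chlorohydrin malonate 3 (not isolated), via epoxy malonate 4 (not isolated), via hydroxymethylcyclopropane diester 5 (not isolated)
Conditions: NaOMe (1.0 equiv), MeOH, rt then reflux
Reagents that add atoms: none
Why: Known domino malonate alkylation, epoxide re-closure, cyclopropanation and lactonisation of epichlorohydrin with a dialkyl malonate: the malonate anion opens the epoxide at its CH2 to give 3, the alkoxide closes epoxide 4 with loss of chloride, and 3-exo-tet attack of the malonate anion at the epoxide CH inverts the epichlorohydrin carbon and sets C5 as R in 5, while the cis ring fusion on lactonisation fixes C1 as S.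

Step 2
Reactants: 7 5-bromo-2-methoxyphenol
Product: 8 2-(benzyloxy)-4-bromo-1-methoxybenzene
Conditions: BnBr, K2CO3, DMF, 60 °C
Reagents that add atoms: benzyl bromide, BrCc1ccccc1
Why: Williamson ether synthesis on a phenoxide with a reactive benzylic bromide, which masks the acidic phenol before the Grignard reagent is made.

Step 3
Reactants: 8 2-(benzyloxy)-4-bromo-1-methoxybenzene
Product: 9 3-benzyloxy-4-methoxyphenylmagnesium bromide (THF solution, titrated and used directly in step 6)
Conditions: Mg turnings, I2 (cat.), THF, reflux
Reagents that add atoms: magnesium, [Mg]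
Why: Grignard formation by magnesium insertion into the aryl C–Br bond, which the methyl and benzyl aryl ethers tolerate.

Step 4
Reactants: 10 4-benzyloxy-3-methoxybenzaldehyde
Product: 11 (4-benzyloxy-3-methoxyphenyl)methanol
Conditions: NaBH4, MeOH, 0 °C to rt
Reagents that add atoms: none
Why: Borohydride reduction of an aromatic aldehyde to the benzylic alcohol, with no other reducible group present.

Step 5
Reactants: 11 (4-benzyloxy-3-methoxyphenyl)methanol
Product: 12 4-benzyloxy-3-methoxybenzyl bromide
Conditions: PBr3 (0.4 equiv), CH2Cl2, 0 °C; used freshly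
Reagents that add atoms: phosphorus tribromide, BrP(Br)Br
Why: Bromination of an electron-rich benzylic alcohol with PBr3 through its phosphite ester and bromide displacement, fast at 0 °C so that the aryl benzyl ether is kept.

Step 6
Reactants: 6 methyl (1S,5R)-2-oxo-3-oxabicyclo[3.1.0]hexane-1-carboxylate; 9 3-benzyloxy-4-methoxyphenylmagnesium bromide; 12 4-benzyloxy-3-methoxybenzyl bromide
Product: 14 methyl (3R,4R)-3-(4-benzyloxy-3-methoxybenzyl)-4-(3-benzyloxy-4-methoxybenzyl)-2-oxotetrahydrofuran-3-carboxylate, via bromomagnesium lactone ester enolate 13 (not isolated)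
Conditions: 9 (1.1 equiv), CuBr·SMe2 (10 mol%), THF, −40 to −20 °C; then 12 (1.5 equiv), DMPU, −20 to 40 °C; aq. NH4Cl
Reagents that add atoms: none
Why: Transmetalation of 9 to copper gives an arylcuprate that attacks the unsubstituted cyclopropane CH2 of the bicycle in an SN2-like oxidative addition, the bond from this CH2 to the quaternary carbon breaks towards the two carbonyl groups, and reductive elimination forms the aryl–CH2 bond and leaves the chelated bromomagnesium lactone–ester enolate 13. The closest known reaction type is the copper-catalysed homoconjugate (homo-Michael) addition of Grignard reagents to 2-oxo-3-oxabicyclo[3.1.0]hexane-1-carboxylates, here followed by C-benzylation of the α-methoxycarbonyl lactone enolate as in a conjugate addition–enolate trapping sequence, for which DMPU loosens the magnesium chelate. No ring is closed; the cyclopropane is opened and the lactone ring is kept. C4 is the former ring-fusion carbon and is not touched, so its R configuration from epichlorohydrin is carried over, and the new quaternary C3 should form by approach of 12 to the enolate face opposite the C4 arylmethyl group, which places the two arylmethyl arms trans (3R). The step needs attack at the cyclopropane CH2 and not at the ring-fusion CH or at a carbonyl group, which the least hindered position of the doubly activated ring, copper catalysis and low temperature secure, and it needs C- over O-alkylation, which the soft benzylic bromide favours; the C3 configuration is not critical because it is reset in step 7.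

Step 7
Reactants: 14 methyl (3R,4R)-3-(4-benzyloxy-3-methoxybenzyl)-4-(3-benzyloxy-4-methoxybenzyl)-2-oxotetrahydrofuran-3-carboxylate
Product: 16 (3R,4R)-3-(4-benzyloxy-3-methoxybenzyl)-4-(3-benzyloxy-4-methoxybenzyl)dihydrofuran-2(3H)-one, via C3-epimeric lactone mixture 15 (not isolated)
Conditions: LiCl, H2O, DMSO, 140 °C; then DBU (cat.), toluene, 80 °C
Reagents that add atoms: none
Why: Krapcho demethoxycarbonylation (chloride attacks the ester methyl group in an SN2 step, the carboxylate loses CO2 and the lactone enolate is protonated by water) leaves C4 untouched and gives the C3 epimer mixture 15, which DBU equilibrates through the enolate to the more stable trans lactone, so that C3 is set as R by thermodynamic control from the C4 centre.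

Step 8
Reactants: 16 (3R,4R)-3-(4-benzyloxy-3-methoxybenzyl)-4-(3-benzyloxy-4-methoxybenzyl)dihydrofuran-2(3H)-one
Product: 17 (3R,4R)-3-(4-hydroxy-3-methoxybenzyl)-4-(3-hydroxy-4-methoxybenzyl)dihydrofuran-2(3H)-one (CNP0309867.1)
Conditions: H2 (1 atm), Pd/C (10% Pd on carbon), EtOAc–MeOH, rt
Reagents that add atoms: none
Why: Palladium-catalysed hydrogenolysis of the two benzyl aryl ethers, under which the lactone, the methyl ethers and the benzylic C–C bonds are inert and no stereocentre is touched.

**Compound list**

1 | (R)-epichlorohydrin | ClC[C@H]1CO1 | starting material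
2 | dimethyl malonate | COC(=O)CC(=O)OC | starting material
3 | dimethyl 2-[(2R)-3-chloro-2-hydroxypropyl]propanedioate (present as its sodium alkoxide) | ClC[C@H](O)CC(C(=O)OC)C(=O)OC | intermediate
4 | dimethyl 2-{[(2R)-oxiran-2-yl]methyl}propanedioate | COC(=O)C(C[C@@H]1CO1)C(=O)OC | intermediate
5 | dimethyl (2R)-2-(hydroxymethyl)cyclopropane-1,1-dicarboxylate (present as its sodium alkoxide) | OC[C@@H]1CC1(C(=O)OC)C(=O)OC | intermediate
6 | methyl (1S,5R)-2-oxo-3-oxabicyclo[3.1.0]hexane-1-carboxylate | O=C1OC[C@@H]2C[C@]12C(=O)OC | intermediate
7 | 5-bromo-2-methoxyphenol | COc1ccc(Br)cc1O | starting material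
8 | 2-(benzyloxy)-4-bromo-1-methoxybenzene | COc1ccc(Br)cc1OCc1ccccc1 | intermediate
9 | 3-benzyloxy-4-methoxyphenylmagnesium bromide | COc1ccc([Mg]Br)cc1OCc1ccccc1 | intermediate
10 | 4-benzyloxy-3-methoxybenzaldehyde (O-benzylvanillin) | COc1cc(C=O)ccc1OCc1ccccc1 | starting material
11 | (4-benzyloxy-3-methoxyphenyl)methanol | COc1cc(CO)ccc1OCc1ccccc1 | intermediate
12 | 4-benzyloxy-3-methoxybenzyl bromide | COc1cc(CBr)ccc1OCc1ccccc1 | intermediate
13 | bromomagnesium enolate of methyl (4R)-4-(3-benzyloxy-4-methoxybenzyl)-2-oxotetrahydrofuran-3-carboxylate | COc1ccc(C[C@H]2COC(O[Mg]Br)=C2C(=O)OC)cc1OCc1ccccc1 | intermediate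
14 | methyl (3R,4R)-3-(4-benzyloxy-3-methoxybenzyl)-4-(3-benzyloxy-4-methoxybenzyl)-2-oxotetrahydrofuran-3-carboxylate | COc1ccc(C[C@H]2COC(=O)[C@@]2(Cc2ccc(OCc3ccccc3)c(OC)c2)C(=O)OC)cc1OCc1ccccc1 | intermediate
15 | (4R)-3-(4-benzyloxy-3-methoxybenzyl)-4-(3-benzyloxy-4-methoxybenzyl)dihydrofuran-2(3H)-one, mixture of C3 epimers | COc1ccc(C[C@H]2COC(=O)C2Cc2ccc(OCc3ccccc3)c(OC)c2)cc1OCc1ccccc1 | intermediate
16 | (3R,4R)-3-(4-benzyloxy-3-methoxybenzyl)-4-(3-benzyloxy-4-methoxybenzyl)dihydrofuran-2(3H)-one | COc1ccc(C[C@H]2COC(=O)[C@@H]2Cc2ccc(OCc3ccccc3)c(OC)c2)cc1OCc1ccccc1 | intermediate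
17 | (3R,4R)-3-(4-hydroxy-3-methoxybenzyl)-4-(3-hydroxy-4-methoxybenzyl)dihydrofuran-2(3H)-one | COc1ccc(C[C@H]2COC(=O)[C@@H]2Cc2ccc(O)c(OC)c2)cc1O | target

**Step count**

Total: 8 steps. Longest linear sequence: 5 steps (steps 2, 3, 6, 7, 8 from 7; the branch from 10 through steps 4, 5, 6, 7, 8 is equally long).

**Steps most likely to fail**

1. Step 6. The chelated magnesium enolate may be benzylated too slowly, so that only the ring-opened, protonated lactone ester is obtained after work-up. Residual aryl-metal may also be consumed by copper-mediated coupling with the benzyl bromide, and the Grignard reagent may add to a carbonyl group if the copper cycle is slow. The fallback sets out from 6 and 9 and moves the benzylation to a lithium lactone enolate after the ester is removed. The same copper-catalysed opening is run alone and quenched with aqueous NH4Cl to give methyl (4R)-4-(3-benzyloxy-4-methoxybenzyl)-2-oxotetrahydrofuran-3-carboxylate F1. Krapcho demethoxycarbonylation (LiCl, wet DMSO, 140 °C) then gives (R)-4-(3-benzyloxy-4-methoxybenzyl)dihydrofuran-2(3H)-one F2. Its lithium enolate (LiHMDS, THF, −78 °C) is alkylated with 12 from the face opposite the C4 arm, which should give the trans lactone directly. The fallback comes back to the route at 16.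

2. Step 7. Demethoxycarbonylation at the hindered quaternary centre may stall, chloride may open the lactone at C5 on prolonged heating, and epimerisation to trans may stay incomplete. The fallback sets out from 14 and replaces the chloride-mediated dealkylation by hydrolysis and thermal decarboxylation. KOH in aqueous MeOH–THF hydrolyses the methyl ester (and opens the lactone), and acidification with HCl closes the lactone again to give (4R)-3-(4-benzyloxy-3-methoxybenzyl)-4-(3-benzyloxy-4-methoxybenzyl)-2-oxotetrahydrofuran-3-carboxylic acid F3 as a C3 epimer mixture. Heating F3 in toluene at reflux should bring about loss of CO2 from the malonic-type acid. The fallback comes back to the route at 15, which DBU equilibrates to 16 as in step 7.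

3. Step 1. Direct displacement of chloride by the malonate competes with epoxide opening and leads to the enantiomeric lactone, so enantiomeric purity may be eroded; oligomerisation of epichlorohydrin under alkoxide may lower the throughput. The fallback uses a glycidyl electrophile that reacts only by direct displacement. Commercial (R)-glycidol (OC[C@@H]1CO1) with Tf2O and pyridine in CH2Cl2 at −20 °C gives (S)-glycidyl trifluoromethanesulfonate F4. The sodium salt of 2 (NaH, THF, 0 °C) displaces the triflate at the CH2–O carbon without touching the epoxide. The fallback sets out from 2 and comes back to the route at 4, which goes on under base through 5 to 6 as in step 1.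

**Further compounds**

F1 | step 6 | methyl (4R)-4-(3-benzyloxy-4-methoxybenzyl)-2-oxotetrahydrofuran-3-carboxylate (C3 epimers) | COc1ccc(C[C@H]2COC(=O)C2C(=O)OC)cc1OCc1ccccc1
F2 | step 6 | (R)-4-(3-benzyloxy-4-methoxybenzyl)dihydrofuran-2(3H)-one | COc1ccc(C[C@H]2COC(=O)C2)cc1OCc1ccccc1
F3 | step 7 | (4R)-3-(4-benzyloxy-3-methoxybenzyl)-4-(3-benzyloxy-4-methoxybenzyl)-2-oxotetrahydrofuran-3-carboxylic acid (C3 epimers) | COc1ccc(C[C@H]2COC(=O)C2(Cc2ccc(OCc3ccccc3)c(OC)c2)C(=O)O)cc1OCc1ccccc1
F4 | step 1 | (S)-glycidyl trifluoromethanesulfonate | FC(F)(F)S(=O)(=O)OC[C@@H]1CO1
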